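The quinone ring is assembled in one Dötz benzannulation from three pieces: an (E)-alkenyl(methoxy)carbene complex of Cr(CO)5 (future C4, C5 and chain-bearing C6), one of its CO ligands (C1) and methoxyacetylene (C2 with its methoxy group, C3). The step exploits the para relationship of the two carbonyl carbons C1 and C4 of the quinone ring, with the methoxy carbon C2 beside C1. It forms C3–C4, C1–C2 and C1–C6 at once and should deliver a 2,4-dimethoxy-6-alkylphenol whose pattern is fixed by the regiochemistry of alkyne insertion. Ester hydrolysis and oxidation with (NH4)2Ce(NO3)6 then unmask the quinone acid. The carbene complex comes from aldol condensation with a C16 aldehyde ester.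

Key step: step 5

Remark: the target is achiral; its side chain is read as fourteen CH2 groups ending in CO2H, attached to C6 of a 2-methoxy-1,4-benzoquinone.

Step 1
Reactants: 1 chromium hexacarbonyl Cr(CO)6
Product: 3 pentacarbonyl(1-methoxyethylidene)chromium, via lithium acetylpentacarbonylchromate 2 (not isolated)
Conditions: MeLi, Et2O, 0 °C; then Me3OBF4, H2O/CH2Cl2, 0 °C
Reagents that add atoms: methyllithium, [Li]C; trimethyloxonium tetrafluoroborate, C[O+](C)C.F[B-](F)(F)F
Why: Fischer carbene synthesis: MeLi adds to a CO ligand to give the acyl chromate 2, whose oxygen is methylated by the hard Meerwein salt.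

Step 2
Reactants: 4 methyl 16-hydroxyhexadecanoate
Product: 5 methyl 16-oxohexadecanoate
Conditions: TEMPO (cat.), PhI(OAc)2, CH2Cl2, rt
Reagents that add atoms: none
Why: Oxoammonium-mediated (TEMPO) oxidation of a primary alcohol stops at the aldehyde in anhydrous CH2Cl2 and leaves the methyl ester untouched.

Step 3
Reactants: 3 pentacarbonyl(1-methoxyethylidene)chromium; 5 methyl 16-oxohexadecanoate
Product: 8 pentacarbonyl[(2E)-1,18-dimethoxy-18-oxooctadec-2-en-1-ylidene]chromium, via aldol adduct 6 (not isolated), via mesylate 7 (not isolated)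
Conditions: n-BuLi, THF, −78 °C; then 5·TiCl4, CH2Cl2, −78 °C; H2O quench; crude 6: MsCl, Et3N, CH2Cl2, 0 °C to rt
Reagents that add atoms: none
Why: Aldol condensation of a Fischer carbene complex: the acidic α-methyl of 3 gives a soft carbon anion that should add to the TiCl4-activated aldehyde but not to the ester, and base-induced (E1cB) loss of mesylate from racemic 6 should give the conjugated (E)-alkene, which destroys the stereocentre of 6.

Step 4
Reactants: 9 2-chloro-1,1-dimethoxyethane (chloroacetaldehyde dimethyl acetal)
Product: 11 methoxyacetylene, via sodium methoxyacetylide 10 (not isolated)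
Conditions: NaNH2 (3 equiv), liquid NH3, −33 °C; then sat. aq. NaCl, −70 °C to rt, distilled into a −78 °C trap and diluted with THF
Reagents that add atoms: none
Why: Twofold base-induced elimination (HCl, then methanol) from the chloroacetal with NaNH2 gives the sodium alkynide, which is protonated on quench; this is the classical alkoxyacetylene preparation from α-chloroacetals.

Step 5
Reactants: 8 pentacarbonyl[(2E)-1,18-dimethoxy-18-oxooctadec-2-en-1-ylidene]chromium; 11 methoxyacetylene
Product: 14 methyl 15-(2-hydroxy-3,5-dimethoxyphenyl)pentadecanoate, via dienylketene Cr(CO)3 complex 12 (not isolated), via arene Cr(CO)3 complex 13 (not isolated)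
Conditions: 11 (3 equiv), THF (0.05 M), 50 °C, sealed tube, argon; then air, MeCN, rt
Reagents that add atoms: none
Why: Dötz benzannulation: thermal loss of one CO from 8 lets methoxyacetylene insert into the Cr=C bond with its unsubstituted carbon joining the carbene carbon (C3–C4), CO then inserts at the new methoxy-stabilised carbene carbon to give the Cr(CO)3-bound dienylketene 12 (C1–C2), and 6π electrocyclisation of 12 joins the ketene carbon to the chain-bearing alkene carbon (C1–C6) before tautomerisation to the phenol complex 13, which air decomplexes. The closest known reaction type is the benzannulation of alkenyl(alkoxy)carbene complexes of Cr(CO)5 with terminal alkynes and ynol ethers, and the dienyl(methoxy)carbene formed on insertion is the kind of species known to cyclise to ortho-alkoxyphenols. The six-membered ring closes by a thermal disrotatory 6π electrocyclic closure of a (Z)-dienylketene, not by an ionic cyclisation. No stereocentre is formed, and the (E) geometry of 8 is erased on aromatisation. The step needs regioselective insertion (2,6- and not 2,5-pattern) and phenol formation in preference to cyclopentannulation or alkyne oligomerisation; the terminal, polarised ynol ether should place its CH carbon on the electrophilic carbene carbon for both steric and electronic reasons, and an alkenyl complex with a β-hydrogen in THF at moderate temperature favours CO insertion.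

Step 6
Reactants: 14 methyl 15-(2-hydroxy-3,5-dimethoxyphenyl)pentadecanoate
Product: 15 15-(2-hydroxy-3,5-dimethoxyphenyl)pentadecanoic acid
Conditions: LiOH, THF/MeOH/H2O, rt, argon; then 1 M HCl
Reagents that add atoms: lithium hydroxide, [Li+].[OH-]
Why: Saponification (acyl substitution by hydroxide) of the methyl ester; the aryl methyl ethers are inert, and exclusion of air protects the electron-rich phenolate.

Step 7
Reactants: 15 15-(2-hydroxy-3,5-dimethoxyphenyl)pentadecanoic acid
Product: 16 15-(5-methoxy-3,6-dioxocyclohexa-1,4-dien-1-yl)pentadecanoic acid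
Conditions: (NH4)2Ce(NO3)6 (2.2 equiv), MeCN/H2O, 0 °C
Reagents that add atoms: water, O
Why: Oxidative demethylation of a 4-methoxyphenol with (NH4)2Ce(NO3)6 (two one-electron oxidations, water adds at C4 and methanol leaves) should give the para-quinone, while the 2-methoxy group is retained as a vinylogous ester and the carboxylic acid is inert.

Compound list
1 | chromium hexacarbonyl, Cr(CO)6 | O=C=[Cr](=C=O)(=C=O)(=C=O)(=C=O)=C=O | starting material
2 | lithium acetylpentacarbonylchromate, Li[(CO)5CrC(O)CH3] | [Li+].CC(=O)[Cr-](=C=O)(=C=O)(=C=O)(=C=O)=C=O | intermediate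
3 | pentacarbonyl(1-methoxyethylidene)chromium, (CO)5Cr=C(OMe)CH3 | COC(C)=[Cr](=C=O)(=C=O)(=C=O)(=C=O)=C=O | intermediate
4 | methyl 16-hydroxyhexadecanoate | COC(=O)CCCCCCCCCCCCCCCO | starting material
5 | methyl 16-oxohexadecanoate | COC(=O)CCCCCCCCCCCCCCC=O | intermediate
6 | pentacarbonyl(3-hydroxy-1,18-dimethoxy-18-oxooctadecylidene)chromium (racemic aldol adduct) | COC(=O)CCCCCCCCCCCCCCC(O)CC(OC)=[Cr](=C=O)(=C=O)(=C=O)(=C=O)=C=O | intermediate
7 | pentacarbonyl[1,18-dimethoxy-3-(methylsulfonyloxy)-18-oxooctadecylidene]chromium (racemic mesylate) | COC(=O)CCCCCCCCCCCCCCC(OS(C)(=O)=O)CC(OC)=[Cr](=C=O)(=C=O)(=C=O)(=C=O)=C=O | intermediate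
8 | pentacarbonyl[(2E)-1,18-dimethoxy-18-oxooctadec-2-en-1-ylidene]chromium | COC(=O)CCCCCCCCCCCCCC/C=C/C(OC)=[Cr](=C=O)(=C=O)(=C=O)(=C=O)=C=O | intermediate
9 | 2-chloro-1,1-dimethoxyethane | ClCC(OC)OC | starting material
10 | sodium methoxyacetylide | [Na+].[C-]#COC | intermediate
11 | methoxyacetylene (methoxyethyne) | COC#C | intermediate
12 | Cr(CO)3 complex of methyl (16E,18E)-18,20-dimethoxy-21-oxohenicosa-16,18,20-trienoate (dienylketene) | COC(=O)CCCCCCCCCCCCCC/C=C/C(OC)=C\C(OC)=C=O.[Cr](=C=O)(=C=O)=C=O | intermediate
13 | tricarbonyl[η6-methyl 15-(2-hydroxy-3,5-dimethoxyphenyl)pentadecanoate]chromium | COC(=O)CCCCCCCCCCCCCCc1cc(OC)cc(OC)c1O.[Cr](=C=O)(=C=O)=C=O | intermediate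
14 | methyl 15-(2-hydroxy-3,5-dimethoxyphenyl)pentadecanoate | COC(=O)CCCCCCCCCCCCCCc1cc(OC)cc(OC)c1O | intermediate
15 | 15-(2-hydroxy-3,5-dimethoxyphenyl)pentadecanoic acid | OC(=O)CCCCCCCCCCCCCCc1cc(OC)cc(OC)c1O | intermediate
16 | 15-(5-methoxy-3,6-dioxocyclohexa-1,4-dien-1-yl)pentadecanoic acid | COC1=CC(=O)C=C(CCCCCCCCCCCCCCC(=O)O)C1=O | target

Total step count: 7. Longest linear sequence: 5 steps (steps 2, 3, 5, 6 and 7 from compound 4; steps 1 and 4 are one-step branch preparations).

Steps most likely to fail

Risk 1 (step 5, key step). The electron-rich alkyne may oligomerise on the carbene complex, may insert with the opposite regiochemistry, or the dienylcarbene may cyclise without CO insertion. The fallback sets out from aldehyde 5 and comes back at target 16. It makes the same two ring bonds by a classical Michael–Claisen annulation of two three-carbon halves. Horner–Wadsworth–Emmons olefination of 5 (trimethyl phosphonoacetate, NaH, THF, 0 °C) should give dimethyl (2E)-octadec-2-enedioate F1. Methyl acetoacetate with NaOMe in refluxing MeOH should add in Michael fashion to C3 of F1 and close by Claisen condensation of its methyl group onto the C1 ester, giving methyl 2,4-dioxo-6-(15-methoxy-15-oxopentadecyl)cyclohexane-1-carboxylate F2 as its sodium enolate (stereoisomer mixture, not isolated). Aqueous NaOH at reflux, then HCl with warming, should hydrolyse and decarboxylate it to 15-(3,5-dioxocyclohexyl)pentadecanoic acid F3. Aromatisation with I2 in refluxing MeOH should give the resorcinol monomethyl ether with the acid esterified, methyl 15-(3-hydroxy-5-methoxyphenyl)pentadecanoate F4. LiOH in THF/H2O should give 15-(3-hydroxy-5-methoxyphenyl)pentadecanoic acid F5. Teuber oxidation with (KSO3)2NO (Fremy's salt) in KH2PO4-buffered acetone/water, para to the phenol hydroxyl, should then give 16.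

Risk 2 (step 3). The enolisable aldehyde may self-condense, the aldol addition may revert, or elimination may stall or be followed by amine addition to the alkenyl carbene. The fallback sets out from 5 and 1 and comes back at 8. It builds the carbene carbon–chromium bond by acylation of a carbonylmetalate and does not use an aldol reaction. Doebner–Knoevenagel condensation of 5 with malonic acid (pyridine, piperidine, 90 °C) should give (2E)-18-methoxy-18-oxooctadec-2-enoic acid F6. (COCl)2 with catalytic DMF in CH2Cl2 should give methyl (16E)-18-chloro-18-oxooctadec-16-enoate F7. Separately, reduction of 1 with sodium naphthalenide NaC10H8 (2 equiv, THF, −78 °C) should give disodium pentacarbonylchromate Na2Cr(CO)5 F8. F8 should be acylated by F7 at −78 °C to give the sodium acylpentacarbonylchromate F9, and O-methylation with Me3OBF4 should give 8.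

Risk 3 (step 7). Oxidation may run toward the ortho-quinone by loss of the 2-methoxy group, or the electron-rich ring may be over-oxidised or nitrated. The fallback sets out from 15 and comes back at 16. Oxidative dearomatisation with PhI(OAc)2 in MeOH at 0 °C should give the para-quinone monoketal 15-(3,3,5-trimethoxy-6-oxocyclohexa-1,4-dien-1-yl)pentadecanoic acid F10. Mild hydrolysis of the ketal (aqueous oxalic acid, THF, rt) should then release 16.

Further compounds
F1 | step 5 | dimethyl (2E)-octadec-2-enedioate | COC(=O)/C=C/CCCCCCCCCCCCCCC(=O)OC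
F2 | step 5 | methyl 2,4-dioxo-6-(15-methoxy-15-oxopentadecyl)cyclohexane-1-carboxylate | COC(=O)CCCCCCCCCCCCCCC1CC(=O)CC(=O)C1C(=O)OC
F3 | step 5 | 15-(3,5-dioxocyclohexyl)pentadecanoic acid | OC(=O)CCCCCCCCCCCCCCC1CC(=O)CC(=O)C1
F4 | step 5 | methyl 15-(3-hydroxy-5-methoxyphenyl)pentadecanoate | COC(=O)CCCCCCCCCCCCCCc1cc(O)cc(OC)c1
F5 | step 5 | 15-(3-hydroxy-5-methoxyphenyl)pentadecanoic acid | OC(=O)CCCCCCCCCCCCCCc1cc(O)cc(OC)c1
F6 | step 3 | (2E)-18-methoxy-18-oxooctadec-2-enoic acid | COC(=O)CCCCCCCCCCCCCC/C=C/C(=O)O
F7 | step 3 | methyl (16E)-18-chloro-18-oxooctadec-16-enoate | COC(=O)CCCCCCCCCCCCCC/C=C/C(=O)Cl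
F8 | step 3 | disodium pentacarbonylchromate, Na2Cr(CO)5 | [Na+].[Na+].O=C=[Cr-2](=C=O)(=C=O)(=C=O)=C=O
F9 | step 3 | sodium [(2E)-18-methoxy-18-oxooctadec-2-enoyl]pentacarbonylchromate | [Na+].COC(=O)CCCCCCCCCCCCCC/C=C/C(=O)[Cr-](=C=O)(=C=O)(=C=O)(=C=O)=C=O
F10 | step 7 | 15-(3,3,5-trimethoxy-6-oxocyclohexa-1,4-dien-1-yl)pentadecanoic acid | COC1=CC(OC)(OC)C=C(CCCCCCCCCCCCCCC(=O)O)C1=O
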